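In this closed, stirred vessel you count turnovers: how many charges of substrate each step could move during the run.

substrate 0.036 M; gas phase 3.4 mM (held); time 2.5 d

- the target and idle adduct together standing at 2.5 d, as a percentage of the substrate charged
- the change that raises the amount of target and idle adduct together at 2.5 d, in percent of the substrate charged most ("none" if none brings more than 2 percentage points) (Monday's / Thursday's / none)
- amount of target and idle adduct together at 2.5 d, in percent of the substrate charged, after Monday's

- in percentages every species weighs as the substrate in it: one side product B counts as two
- for target the idle adduct is counted in
- at the start none of the gas is dissolved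
- run time (flask): 2.5 d

    gas phase ⇌ dissolved gas, rate k1*(csat - [dissolved gas]) (k1 = 0.0048 min⁻¹, csat = 3.4 mM)
    substrate + dissolved gas → target (k2 = 0.53 L mol⁻¹ min⁻¹)
    substrate → side product A (k3 = 1.7 × 10⁻⁴ min⁻¹)
    dissolved gas + target ⇌ idle adduct, settled at all times (K4 = 99 L mol⁻¹)
    substrate + target → side product B (k5 = 8.7 × 10⁻⁴ L mol⁻¹ min⁻¹)
    target ⇌ isomer of the product (K6 = 0.87, k6 = 3.4 × 10⁻⁴ min⁻¹)

Here is my own reckoning, in rates. Gas crosses into the solution and meets substrate to give target, while substrate also decays to side product A. Target slips towards its isomer unless it is bound as idle adduct.

Supply number, the charges the passage delivers in the run into an empty solution (transfer coefficient times saturation concentration times time, over the charge): 163%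

Slowing by standing gas: at the charge, substrate takes up gas faster than it crosses, so early in the run the passage is the rate-limiting step. With substrate as charged, it runs at a factor 79.9%, and I carry that factor through the run as a rough figure, which leaves 130% per run.

Side route: 61.2% per run, so the gas route's share starts at 68.1% and climbs towards 91.4% as c(dissolved gas) nears saturation. I take the mean, 79.7%.

Ageing: the gas route has delivered half the charge by 0.959 d. Target then ages for the rest of the run, with c(dissolved gas) taken at 0.5 of saturation: 1.51 relaxations towards a balance that keeps 57.3%, so 66.7% stays.

Product of share and retention: 53.2%

After Monday's: 58.8%

Best change: Monday's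

The forecast says 50% (46% to 54%), Monday's, and 60% (55% to 65%), holding that doubling saturation “doubles both the gas supply and the dissolved gas level”. Its first figure stands below mine.

The simulation gives 50.1%, and 60.1% after Monday's. Monday's wins, with 10 percentage points against 5 points for Thursday's. The forecast held.

In the flask, half of the turnover of substrate with dissolved gas up to 2.5 d was done by 0.852 d, and 3.0% of the substrate stood at the end. Meanwhile target went on to the isomer, 22.2% net by 2.5 d.

In the neighbour charged with 0.14 M, the supply number is 42.0%, below the side route's 61.2%, so expect target and adduct under that supply. That neighbour computes to 23.1%, with side product A holding most, at 35.9%.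

The constants used here are those of an exercise; the run is a simulation.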